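## The problem

The target 27 is a 6-acetyl-7-hydroxy-2H-chromene. Its only stereocentre is the quaternary ether carbon C2 (R), which carries a methyl group and a CH2O arm esterified with (E)-ferulic acid. Because C2 stands alone, no other centre can relay its configuration, so it must be bought or set by a reagent and then never ionised. Forming O1–C2 through a tertiary cation would racemise it, so O1 has to arrive as the oxygen of an intact tertiary alcohol and the ring ether has to be closed at C8a. The benzene ring is 1,2,4,5-substituted (C4a alkyl, C6 acetyl, C7 OH, C8a O1), and acylating or alkylating a resorcinol to reach this pattern raises a C6-versus-C8 regiochemical question. Three groups are fragile: the feruloyl ester with its free phenol and conjugated alkene (no organolithiums, alkoxides or strong oxidants), the acid-sensitive C3=C4 chromene alkene, and the enolisable, oxidisable ortho-hydroxyacetophenone. The feature that opens the key step is the carbocycle itself. C7–OH and C8a–O1 are meta like the carbonyls of a cyclohexane-1,3-dione, C6 carries a carbonyl carbon, C5 and C8 are CH, and C4a carries the C4–C3–C2 chain. This is the pattern produced when malonate is annulated onto an α-substituted methyl vinyl ketone, so every ring substituent can be placed by connectivity.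

## Retrosynthesis

**Feruloyl ester C–O bond.** The last bond cut is the acyl–oxygen bond between the C2 hydroxymethyl arm and the feruloyl carbonyl of 27. The cinnamate would not survive MeLi, NaOCH3 or DDQ, so it is attached last. Cutting here, and not at the cinnamate C=C, keeps ferulic acid 23 as a bought unit with its E geometry. The precursors are chromene diol 22 and the phenol-silylated acid 25, made in one step from 23 through 24. The forward reaction must acylate the primary, neopentyl-type alcohol of 22 in preference to the chelated C7 phenol, and the ferulate phenol of 26 must then be freed without touching the ester.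

**C3=C4 alkene.** Diol 22 is traced through silyl ether 21 to the saturated chroman 20 by adding two hydrogens across C3=C4. Carrying an alkene or a C4 oxygen through the ring synthesis would place an allylic or benzylic leaving group next to the stereocentre under acid and base, whereas plain CH2 groups are inert. The forward reaction is a hydride abstraction at C4, which is para to the C7 hydroxyl. It is run on silyl ether 20 so that the primary hydroxyl cannot trap the benzylic cation, and desilylation of 21 follows.

**Acetyl C–CH3 bond.** The acetyl methyl of 20 is disconnected to carboxylic acid 19, which comes from methyl ester 18. This is the price of malonate, which delivers C6 at the carboxylate level. An acetoacetate partner would give the acetyl group directly but would open competing aldol closures in the annulation. The forward reaction asks MeLi to stop at the ketone, which the dilithium gem-diolate of a lithium carboxylate ensures.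

**Aromatic ring and O1–C8a bond.** Salicylate 18 is the dehydro form of the bicyclic vinylogous ester 16, and 16 is opened at O1–C8a to the tertiary alcohol and C8a ketone of dione ester 15. The order is essential. A phenol could be joined to C2 only through a tertiary cation, while a dione takes up the intact hydroxyl by addition–elimination at C8a, so the ether must close before aromatisation. Only C8a is within six-membered reach of the alcohol, which fixes the regiochemistry. The forward steps are a mild acid condensation and the removal of one molecule of hydrogen from C5/C6.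

**C5–C6 and C7–C8 (key disconnection).** Dione ester 15 is cut into enone 12 and dimethyl malonate 13. Against an aromatic starting material this cut places C4a-alkyl, C6-carbonyl, C7-O and C8a-O unambiguously and leaves C2 remote from all bond formation. The precursor falls from a bicyclic, trisubstituted ring to a ten-carbon acyclic enone. The forward reaction must run a Michael addition and a Claisen closure in one flask in the presence of a free tertiary hydroxyl.

**Methylene and methyl ketone of 12.** The exocyclic CH2 (future C5) and the ketone methyl (future C8) are removed in turn. Enone 12 comes from β-amino ketone 10 by quaternisation–elimination, 10 from amino lactone 9 and MeLi, and 9 from lactone 8 by Mannich aminomethylation. Adding MeLi to an α-methylene lactone would invite conjugate addition and anionic oligomerisation, so the methylene is carried as its dimethylamine adduct until after the organolithium step.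

**C3–C4 bond and the stereocentre.** Lactone 8 is the oxidation product of 1,5-diol 6, which comes from alkene 4 by hydroboration. Alkene 4 is cut between the future C3 and C4 into silyl glycidyl ether 2 and allylmagnesium bromide 3, and 2 comes from (S)-2-methylglycidol 1. The epoxide is opened at its CH2 carbon, so the quaternary C–O bond bought in 1 is never broken and becomes O1–C2 of the target.

## Roads not taken

**Alternative 1:** Kabbe spiroannulation and enzymatic desymmetrisation.
- Cut and key step: the pyran ring is cut at C2–C3 and O1–C2. 1-(5-Bromo-2,4-dihydroxyphenyl)ethan-1-one A1 and 2,2-dimethyl-1,3-dioxan-5-one A2 would be condensed with pyrrolidine (enamine aldol, dehydration, oxa-Michael closure) to the spirocyclic chroman-4-one A3. Acetonide hydrolysis would give the prochiral bis(hydroxymethyl)chromanone A4, whose two arms a lipase would have to tell apart. One arm would then be reduced to the C2 methyl, the C4 ketone reduced and dehydrated to the alkene, and bromine exchanged for acetyl by palladium-catalysed coupling.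
- Merits: the benzene ring and both oxygens are bought. The bicyclic core arises in one step, against ten in the chosen plan. The C4 carbonyl gives the chromene alkene without an oxidant.
- Weak points: C2 is made achiral, and its configuration rests on an enzyme distinguishing two CH2OH groups that differ only in remote ring atoms (C3H2 versus O1), so enantiopurity cannot be argued from structure. Deoxygenating one neopentyl-type arm takes several steps while the other stays differentiated. The aryl bromide must survive until the acetyl group is installed.
- Comparison: in ring construction this road is clearly better, but after its key step it is probably no shorter. The chosen plan sets against it a stereocentre bought in 1 with its methyl group in place and never put at risk.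

**Alternative 2:** SNAr closure of the pyran ether.
- Cut and key step: the cut is O1–C8a. The Z-configured tertiary allylic alcohol A5, carrying a 2,4-difluoro-5-acetylphenyl group, would be treated with Cs2CO3 or KOC(CH3)3 so that the alkoxide displaces the fluoride para to the acetyl group and gives fluorochromene A6.
- Merits: O1 arrives on an intact tertiary alcohol, as in the chosen plan. The C3=C4 alkene is present from the start and the acetyl group is bought in its final oxidation state. The sequence would be markedly shorter, so on step economy this road is better.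
- Weak points: a hindered tertiary alkoxide must attack an arene activated by a single para acyl group whose methyl is enolisable under the same base, so aldol self-condensation and intermolecular attack at the ortho-activated fluoride compete. The Z alkene must be made by semi-hydrogenation (Pd/CaCO3 poisoned with Pb(OAc)2) and kept. The remaining fluoride of A6 must be exchanged for hydroxyl by a second SNAr on a base-sensitive aryl ketone. The PMB ether must be removed oxidatively beside the chromene.
- Comparison: the chosen plan is longer. It sets against that the origin of both ring oxygens in carbonyl groups, so no C–F to C–O exchange is needed, and ring bonds formed by enolate and condensation chemistry under mild conditions.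

**Alternative 3:** Diels–Alder benzannulation.
- Cut and key step: the cut is C4a–C5 and C6–C7. The bis(trimethylsilyl) ketene acetal diene A7, a 3,4-dihydro-2H-pyran carrying the stereocentre, would add to but-3-yn-2-one A8 and lose trimethylsilanol to give chroman A9.
- Merits: it also builds the benzene ring onto a chiral-pool pyran precursor, and A7 could be derived from lactone 8. It delivers acetyl and hydroxyl in their final form, saving the separate aromatisation and the ester-to-ketone steps, about three steps on paper. Regiochemistry follows from diene polarisation.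
- Weak points: A7 is a doubly silylated ketene acetal conjugated with a cyclic enol ether, so it is hydrolytically fragile. Making it requires regiocontrolled formation of the endocyclic C4a=C8a enol ether and a kinetic dienolate silylation. With A8, stepwise Mukaiyama–Michael addition without ring closure and ynone polymerisation compete. The chroman-to-chromene dehydrogenation is still required.
- Comparison: it is shorter and equal in the late stage. The chosen plan sets against it isolable intermediates and a ring closure driven by formation of a stabilised β-dicarbonyl anion.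

Key step: step 8

Assumption: hydroxy ketones 10 and 12 and dione 15 are drawn in their open keto forms although each can equilibrate with a cyclic hemiketal or enol tautomer, and the ring-centre epimers of 9, 10, 14, 15, 16 and 17 are carried as mixtures because those centres are removed later.

## Route

Step 1
Reactants: 1 (S)-2-methylglycidol, [(2S)-2-methyloxiran-2-yl]methanol
Product: 2 (R)-triisopropyl[(2-methyloxiran-2-yl)methoxy]silane
Conditions: TIPSCl, imidazole, DMAP (cat.), CH2Cl2, 0 °C to rt
Reagents that add atoms: triisopropylsilyl chloride, CC(C)[Si](Cl)(C(C)C)C(C)C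
Why: Routine silylation of a primary alcohol that leaves the epoxide untouched; the descriptor changes from S to R only because the silyloxymethyl arm now outranks the oxirane CH2. TIPS is chosen to survive methoxide, hydroxide, MeLi, mild acid and DDQ later.

Step 2
Reactants: 2 (R)-triisopropyl[(2-methyloxiran-2-yl)methoxy]silane; 3 allylmagnesium bromide
Product: 4 (R)-2-methyl-1-(triisopropylsilyloxy)hex-5-en-2-ol
Conditions: allylMgBr, CuI (10 mol %), THF, −30 to 0 °C; aq. NH4Cl
Reagents that add atoms: none
Why: Copper-assisted SN2 opening of a 2,2-disubstituted epoxide at its unsubstituted carbon forms the future C3–C4 bond. The quaternary C–O bond is not involved, so configuration is retained.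

Step 3
Reactants: 4 (R)-2-methyl-1-(triisopropylsilyloxy)hex-5-en-2-ol
Product: 6 (R)-5-methyl-6-(triisopropylsilyloxy)hexane-1,5-diol, via alkylborane 5 (not isolated)
Conditions: 9-BBN (2.5 equiv), THF, 0 °C to rt; then NaOH, H2O2, 0 °C to rt
Reagents that add atoms: hydrogen peroxide, OO
Why: Anti-Markovnikov hydroboration–oxidation of a terminal alkene; 9-BBN places boron on the terminal carbon and the tertiary hydroxyl is tolerated with excess reagent.

Step 4
Reactants: 6 (R)-5-methyl-6-(triisopropylsilyloxy)hexane-1,5-diol
Product: 8 (R)-6-methyl-6-[(triisopropylsilyloxy)methyl]tetrahydro-2H-pyran-2-one, via lactol 7 (not isolated)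
Conditions: TEMPO (20 mol %), PhI(OAc)2 (2.5 equiv), CH2Cl2, rt
Reagents that add atoms: none
Why: Oxoammonium oxidation of the primary alcohol gives an aldehyde that closes on the tertiary hydroxyl to lactol 7, which is oxidised on to the δ-lactone (oxidative lactonisation of a 1,5-diol). The tertiary alcohol cannot be oxidised.

Step 5
Reactants: 8 (R)-6-methyl-6-[(triisopropylsilyloxy)methyl]tetrahydro-2H-pyran-2-one
Product: 9 (6R)-3-[(dimethylamino)methyl]-6-methyl-6-[(triisopropylsilyloxy)methyl]tetrahydro-2H-pyran-2-one (C3 epimers)
Conditions: LiN(iPr)2 (1.1 equiv), THF, −78 °C; then CH2=N(CH3)2 iodide, −78 °C to rt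
Reagents that add atoms: N,N-dimethylmethyleneiminium iodide (Eschenmoser's salt), C=[N+](C)C.[I-]
Why: Mannich aminomethylation of the lactone lithium enolate installs the future C5 at the only enolisable position. The amine is kept as a masked methylene so that no Michael acceptor is present in step 6.

Step 6
Reactants: 9 (6R)-3-[(dimethylamino)methyl]-6-methyl-6-[(triisopropylsilyloxy)methyl]tetrahydro-2H-pyran-2-one
Product: 10 (6R)-3-[(dimethylamino)methyl]-6-hydroxy-6-methyl-7-(triisopropylsilyloxy)heptan-2-one (C3 epimers)
Conditions: MeLi (1.15 equiv), THF, −78 °C; aq. NH4Cl at −78 °C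
Reagents that add atoms: methyllithium, [Li]C
Why: Single addition of an organolithium to a δ-lactone; the cyclic lithium hemiketal alkoxide persists at −78 °C and releases the methyl ketone and the tertiary alcohol only on quench.

Step 7
Reactants: 10 (6R)-3-[(dimethylamino)methyl]-6-hydroxy-6-methyl-7-(triisopropylsilyloxy)heptan-2-one
Product: 12 (R)-6-hydroxy-6-methyl-3-methylene-7-(triisopropylsilyloxy)heptan-2-one, via trimethylammonium iodide 11 (not isolated)
Conditions: MeI (5 equiv), Et2O/CH3OH, rt; evaporate; then NaHCO3, CH2Cl2/H2O, rt
Reagents that add atoms: none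
Why: Quaternisation of the Mannich base and E1cB loss of trimethylamine, the classical unmasking of an α-methylene ketone. The enone is used at once to avoid dimerisation.

Step 8
Reactants: 12 (R)-6-hydroxy-6-methyl-3-methylene-7-(triisopropylsilyloxy)heptan-2-one; 13 dimethyl malonate
Product: 15 methyl 5-[(3R)-3-hydroxy-3-methyl-4-(triisopropylsilyloxy)butyl]-2,4-dioxocyclohexane-1-carboxylate (ring centres epimeric), via Michael adduct 14 (not isolated)
Conditions: dimethyl malonate (1.5 equiv), NaOCH3 (2.5 equiv), CH3OH, 0 °C to reflux; then 1 M HCl to pH 3 at 0 °C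
Reagents that add atoms: none
Why: Sodium dimethyl malonate adds in a Michael reaction to the unsubstituted terminus of enone 12 (C5–C6) to give 14; under the same NaOCH3 the methyl ketone of 14 enolises towards its CH3 group (C8) and attacks one malonate ester carbonyl (C7) in a Claisen condensation, expelling methoxide. The closest known reaction type is the malonate–vinyl ketone Michael–Claisen route to 4-alkoxycarbonylcyclohexane-1,3-diones used for dihydroresorcinols. The carbocycle closes in a 6-(enolexo)-exo-trig mode, and the alternative enolate at C4a could only form a four-membered ring, so regiochemistry is fixed by connectivity. The equilibria are pulled forward by deprotonation of the product β-dicarbonyl, which is why more than two equivalents of base are used. Two ring centres (C4a and C6) are created without control and need none, since both become sp2 on aromatisation, and C2 is remote and untouched. The selectivity needed is chemoselectivity against O-addition: oxa-Michael addition or hemiketal formation by the tertiary alkoxide and methoxide addition to the enone are reversible, whereas C-addition followed by Claisen closure is not, so these species should feed the product. Excess malonate suppresses a second Michael addition of 14 to 12, and the hindered TIPS ether should survive methoxide.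

Step 9
Reactants: 15 methyl 5-[(3R)-3-hydroxy-3-methyl-4-(triisopropylsilyloxy)butyl]-2,4-dioxocyclohexane-1-carboxylate
Product: 16 methyl (2R)-2-methyl-7-oxo-2-[(triisopropylsilyloxy)methyl]-3,4,4a,5,6,7-hexahydro-2H-chromene-6-carboxylate (C4a and C6 epimers)
Conditions: PPTS (10 mol %), toluene, 80 °C, 4 Å MS
Reagents that add atoms: none
Why: Acid-catalysed vinylogous ester formation: the tertiary hydroxyl adds to the C8a carbonyl (six-membered hemiketal, the only ring size in reach) and water is lost towards C8. The C2–O bond is never broken, and the β-silyloxy group and the weak acid disfavour ionisation at C2, so the configuration is retained.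

Step 10
Reactants: 16 methyl (2R)-2-methyl-7-oxo-2-[(triisopropylsilyloxy)methyl]-3,4,4a,5,6,7-hexahydro-2H-chromene-6-carboxylate
Product: 18 methyl (R)-7-hydroxy-2-methyl-2-[(triisopropylsilyloxy)methyl]chromane-6-carboxylate, via C6 phenylselenide 17 (not isolated)
Conditions: NaH (1.05 equiv), THF, 0 °C; PhSeCl (1.05 equiv), 0 °C; then 30% H2O2, pyridine, CH2Cl2, 0 °C to rt
Reagents that add atoms: none
Why: α-Selenenylation of the β-keto ester enolate at C6 followed by selenoxide syn-elimination towards C5 gives a cyclohexadienone that tautomerises at once to the phenol. The mild conditions cannot over-oxidise the chroman.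

Step 11
Reactants: 18 methyl (R)-7-hydroxy-2-methyl-2-[(triisopropylsilyloxy)methyl]chromane-6-carboxylate
Product: 19 (R)-7-hydroxy-2-methyl-2-[(triisopropylsilyloxy)methyl]chromane-6-carboxylic acid
Conditions: LiOH·H2O (6 equiv), THF/CH3OH/H2O, 60 °C; then 1 M HCl to pH 3, 0 °C
Reagents that add atoms: lithium hydroxide, [Li+].[OH-]
Why: Saponification of a methyl salicylate; heating is needed because the phenoxide deactivates the ester, and the TIPS ether tolerates aqueous hydroxide.

Step 12
Reactants: 19 (R)-7-hydroxy-2-methyl-2-[(triisopropylsilyloxy)methyl]chromane-6-carboxylic acid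
Product: 20 (R)-1-{7-hydroxy-2-methyl-2-[(triisopropylsilyloxy)methyl]chroman-6-yl}ethan-1-one
Conditions: MeLi (4.5 equiv), THF, 0 °C to rt; inverse quench into cold 1 M HCl
Reagents that add atoms: methyllithium, [Li]C
Why: Addition of MeLi to the lithium carboxylate of a salicylic acid gives a gem-diolate that cannot add a second time and collapses to the methyl ketone on quench. This is the standard route from salicylic acids to ortho-hydroxyacetophenones.

Step 13
Reactants: 20 (R)-1-{7-hydroxy-2-methyl-2-[(triisopropylsilyloxy)methyl]chroman-6-yl}ethan-1-one
Product: 21 (R)-1-{7-hydroxy-2-methyl-2-[(triisopropylsilyloxy)methyl]-2H-chromen-6-yl}ethan-1-one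
Conditions: DDQ (1.5 equiv), 1,4-dioxane, reflux
Reagents that add atoms: none
Why: DDQ dehydrogenation of a chroman to a 2H-chromene: hydride is abstracted from C4, which is para to the C7 hydroxyl and ortho-related to O1, and proton loss from C3 follows. The silyl ether keeps the primary oxygen from trapping the benzylic cation and C2 has no hydrogen to lose.

Step 14
Reactants: 21 (R)-1-{7-hydroxy-2-methyl-2-[(triisopropylsilyloxy)methyl]-2H-chromen-6-yl}ethan-1-one
Product: 22 (R)-1-[7-hydroxy-2-(hydroxymethyl)-2-methyl-2H-chromen-6-yl]ethan-1-one
Conditions: TBAF (1.5 equiv), THF, 0 °C to rt; aq. NH4Cl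
Reagents that add atoms: none
Why: Fluoride cleavage of the primary TIPS ether; the chromene and the aryl ketone are inert to fluoride.

Step 15
Reactants: 23 ferulic acid, (E)-3-(4-hydroxy-3-methoxyphenyl)acrylic acid
Product: 25 (E)-3-[4-(tert-butyldimethylsilyloxy)-3-methoxyphenyl]acrylic acid, via bis-silyl derivative 24 (not isolated)
Conditions: TBSCl (2.4 equiv), imidazole (5 equiv), DMF, rt; then THF/AcOH/H2O (3:1:1), rt
Reagents that add atoms: tert-butyldimethylsilyl chloride, CC(C)(C)[Si](C)(C)Cl
Why: Silylation of both acidic groups, then selective hydrolysis of the much more labile silyl ester; the aryl silyl ether is stable to dilute acetic acid.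

Step 16
Reactants: 22 (R)-1-[7-hydroxy-2-(hydroxymethyl)-2-methyl-2H-chromen-6-yl]ethan-1-one; 25 (E)-3-[4-(tert-butyldimethylsilyloxy)-3-methoxyphenyl]acrylic acid
Product: 26 [(2R)-6-acetyl-7-hydroxy-2-methyl-2H-chromen-2-yl]methyl (E)-3-[4-(tert-butyldimethylsilyloxy)-3-methoxyphenyl]acrylate
Conditions: 25 (1.1 equiv), EDC·HCl (1.3 equiv), DMAP (20 mol %), CH2Cl2, 0 °C to rt
Reagents that add atoms: none
Why: Steglich esterification by acyl transfer, so no substitution at the neopentyl-type carbon is required. The aliphatic alcohol should react in preference to the C7 phenol, which is hydrogen-bonded to the acetyl group and a poor nucleophile.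

Step 17
Reactants: 26 [(2R)-6-acetyl-7-hydroxy-2-methyl-2H-chromen-2-yl]methyl (E)-3-[4-(tert-butyldimethylsilyloxy)-3-methoxyphenyl]acrylate
Product: 27 [(2R)-6-acetyl-7-hydroxy-2-methyl-2H-chromen-2-yl]methyl (E)-3-(4-hydroxy-3-methoxyphenyl)acrylate
Conditions: TBAF (1.1 equiv), AcOH (1.5 equiv), THF, 0 °C
Reagents that add atoms: none
Why: Buffered fluoride removes the aryl silyl ether within minutes, and the acetic acid keeps the medium from becoming basic enough to attack the cinnamate ester or the chromene.

## Compound list

1 | (S)-2-methylglycidol, [(2S)-2-methyloxiran-2-yl]methanol | OC[C@@]1(C)CO1 | starting material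
2 | (R)-triisopropyl[(2-methyloxiran-2-yl)methoxy]silane | CC(C)[Si](OC[C@@]1(C)CO1)(C(C)C)C(C)C | intermediate
3 | allylmagnesium bromide | C=CC[Mg]Br | starting material
4 | (R)-2-methyl-1-(triisopropylsilyloxy)hex-5-en-2-ol | CC(C)[Si](OC[C@@](O)(C)CCC=C)(C(C)C)C(C)C | intermediate
5 | (R)-6-(9-borabicyclo[3.3.1]nonan-9-yl)-2-methyl-1-(triisopropylsilyloxy)hexan-2-ol (formed in the flask) | CC(C)[Si](OC[C@@](O)(C)CCCCB1C2CCCC1CCC2)(C(C)C)C(C)C | intermediate
6 | (R)-5-methyl-6-(triisopropylsilyloxy)hexane-1,5-diol | CC(C)[Si](OC[C@@](O)(C)CCCCO)(C(C)C)C(C)C | intermediate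
7 | (6R)-6-methyl-6-[(triisopropylsilyloxy)methyl]tetrahydro-2H-pyran-2-ol (formed in the flask, anomers) | CC(C)[Si](OC[C@@]1(C)CCCC(O)O1)(C(C)C)C(C)C | intermediate
8 | (R)-6-methyl-6-[(triisopropylsilyloxy)methyl]tetrahydro-2H-pyran-2-one | CC(C)[Si](OC[C@@]1(C)CCCC(=O)O1)(C(C)C)C(C)C | intermediate
9 | (6R)-3-[(dimethylamino)methyl]-6-methyl-6-[(triisopropylsilyloxy)methyl]tetrahydro-2H-pyran-2-one (C3 epimers) | CC(C)[Si](OC[C@@]1(C)CCC(CN(C)C)C(=O)O1)(C(C)C)C(C)C | intermediate
10 | (6R)-3-[(dimethylamino)methyl]-6-hydroxy-6-methyl-7-(triisopropylsilyloxy)heptan-2-one (C3 epimers) | CC(=O)C(CN(C)C)CC[C@@](C)(O)CO[Si](C(C)C)(C(C)C)C(C)C | intermediate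
11 | (5R)-2-acetyl-5-hydroxy-N,N,N,5-tetramethyl-6-(triisopropylsilyloxy)hexan-1-aminium iodide (formed in the flask) | CC(=O)C(C[N+](C)(C)C)CC[C@@](C)(O)CO[Si](C(C)C)(C(C)C)C(C)C.[I-] | intermediate
12 | (R)-6-hydroxy-6-methyl-3-methylene-7-(triisopropylsilyloxy)heptan-2-one | CC(=O)C(=C)CC[C@@](C)(O)CO[Si](C(C)C)(C(C)C)C(C)C | intermediate
13 | dimethyl malonate | COC(=O)CC(=O)OC | starting material
14 | dimethyl 2-[(5R)-2-acetyl-5-hydroxy-5-methyl-6-(triisopropylsilyloxy)hexyl]malonate (formed in the flask) | COC(=O)C(CC(CC[C@@](C)(O)CO[Si](C(C)C)(C(C)C)C(C)C)C(C)=O)C(=O)OC | intermediate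
15 | methyl 5-[(3R)-3-hydroxy-3-methyl-4-(triisopropylsilyloxy)butyl]-2,4-dioxocyclohexane-1-carboxylate (ring centres epimeric) | COC(=O)C1CC(CC[C@@](C)(O)CO[Si](C(C)C)(C(C)C)C(C)C)C(=O)CC1=O | intermediate
16 | methyl (2R)-2-methyl-7-oxo-2-[(triisopropylsilyloxy)methyl]-3,4,4a,5,6,7-hexahydro-2H-chromene-6-carboxylate (C4a and C6 epimers) | COC(=O)C1CC2CC[C@](C)(CO[Si](C(C)C)(C(C)C)C(C)C)OC2=CC1=O | intermediate
17 | methyl (2R)-2-methyl-7-oxo-6-(phenylselanyl)-2-[(triisopropylsilyloxy)methyl]-3,4,4a,5,6,7-hexahydro-2H-chromene-6-carboxylate (formed in the flask) | COC(=O)C1([Se]c2ccccc2)CC2CC[C@](C)(CO[Si](C(C)C)(C(C)C)C(C)C)OC2=CC1=O | intermediate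
18 | methyl (R)-7-hydroxy-2-methyl-2-[(triisopropylsilyloxy)methyl]chromane-6-carboxylate | COC(=O)c1cc2CC[C@](C)(CO[Si](C(C)C)(C(C)C)C(C)C)Oc2cc1O | intermediate
19 | (R)-7-hydroxy-2-methyl-2-[(triisopropylsilyloxy)methyl]chromane-6-carboxylic acid | OC(=O)c1cc2CC[C@](C)(CO[Si](C(C)C)(C(C)C)C(C)C)Oc2cc1O | intermediate
20 | (R)-1-{7-hydroxy-2-methyl-2-[(triisopropylsilyloxy)methyl]chroman-6-yl}ethan-1-one | CC(=O)c1cc2CC[C@](C)(CO[Si](C(C)C)(C(C)C)C(C)C)Oc2cc1O | intermediate
21 | (R)-1-{7-hydroxy-2-methyl-2-[(triisopropylsilyloxy)methyl]-2H-chromen-6-yl}ethan-1-one | CC(=O)c1cc2C=C[C@](C)(CO[Si](C(C)C)(C(C)C)C(C)C)Oc2cc1O | intermediate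
22 | (R)-1-[7-hydroxy-2-(hydroxymethyl)-2-methyl-2H-chromen-6-yl]ethan-1-one | CC(=O)c1cc2C=C[C@](C)(CO)Oc2cc1O | intermediate
23 | ferulic acid, (E)-3-(4-hydroxy-3-methoxyphenyl)acrylic acid | COc1cc(/C=C/C(=O)O)ccc1O | starting material
24 | tert-butyldimethylsilyl (E)-3-[4-(tert-butyldimethylsilyloxy)-3-methoxyphenyl]acrylate (formed in the flask) | COc1cc(/C=C/C(=O)O[Si](C)(C)C(C)(C)C)ccc1O[Si](C)(C)C(C)(C)C | intermediate
25 | (E)-3-[4-(tert-butyldimethylsilyloxy)-3-methoxyphenyl]acrylic acid | COc1cc(/C=C/C(=O)O)ccc1O[Si](C)(C)C(C)(C)C | intermediate
26 | [(2R)-6-acetyl-7-hydroxy-2-methyl-2H-chromen-2-yl]methyl (E)-3-[4-(tert-butyldimethylsilyloxy)-3-methoxyphenyl]acrylate | COc1cc(/C=C/C(=O)OC[C@@]2(C)C=Cc3cc(C(C)=O)c(O)cc3O2)ccc1O[Si](C)(C)C(C)(C)C | intermediate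
27 | [(2R)-6-acetyl-7-hydroxy-2-methyl-2H-chromen-2-yl]methyl (E)-3-(4-hydroxy-3-methoxyphenyl)acrylate | COc1cc(/C=C/C(=O)OC[C@@]2(C)C=Cc3cc(C(C)=O)c(O)cc3O2)ccc1O | target

## Step count and least certain steps

Total: 17 steps. Longest linear sequence: 16 steps (steps 1 to 14, 16 and 17); step 15 is a one-step side branch.

**Step 8 (key step).** The most likely failure is a stalled sequence. The tertiary alkoxide of 12 can add to its own enone or close a hemiketal on the ketone. If these reservoirs drain slowly, the enone is lost to double Michael addition or oligomerisation before Claisen closure, and long exposure to methoxide at reflux could erode the silyl ether. The fallback sets out from 12 and masks the tertiary hydroxyl with TESOTf and 2,6-lutidine at −78 °C as (R)-6-methyl-3-methylene-6-(triethylsilyloxy)-7-(triisopropylsilyloxy)heptan-2-one F1. The same malonate annulation would then give the triethylsilyl-protected dione ester F2, and AcOH/THF/H2O removes the triethylsilyl group to come back at 15.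

**Step 6.** The risk is over-addition after premature collapse of the lithium hemiketal alkoxide, or enolisation of the lactone by MeLi that returns 9. The fallback sets out from 9 and opens the lactone with the aluminium amide from Al(CH3)3 and N,O-dimethylhydroxylamine hydrochloride to the hydroxy Weinreb amide F3. MeMgBr then gives the ketone by the Weinreb ketone synthesis and comes back at 10.

**Step 10.** The risk is selenenylation at C8, the nucleophilic α-carbon of the vinylogous ester, in place of C6, or electrophilic selenium attack on the electron-rich phenol once it forms. The fallback sets out from 16 and uses direct dehydrogenation with DDQ (1.05 equiv, 1,4-dioxane, rt to 60 °C). This removes hydride from the dienol without any α-functionalisation and comes back at 18, with no new compound on the way.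

**Step 13.** The risk is slow hydride abstraction from the acetyl-deactivated chroman with competing oxidative degradation of the free phenol, leaving mixtures of chroman and chromene. The fallback sets out from 20.
- Acetylation (Ac2O, Et3N, DMAP) gives the aryl acetate F4.
- Radical benzylic bromination (NBS, AIBN, PhCF3, reflux) gives the 4-bromochroman F5.
- Elimination with DBU gives the chromene acetate F6.
- Methanolysis with K2CO3 in CH3OH comes back at 21.

**Step 16.** The risk is poor chemoselectivity, with acylation of the chelated C7 phenol or double acylation, or sluggish reaction at the neopentyl-type alcohol. The fallback sets out from 22 and builds the cinnamate on the alcohol instead of coupling it. Meldrum's acid in toluene at 90 °C gives the malonic half-ester F7, and Knoevenagel–Doebner condensation with vanillin (pyridine, piperidine cat.) then forms the E-ferulate with loss of CO2. This comes back at 27 directly, with no protecting group on the ferulate phenol.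

## Further compounds

F1 | step 8 | (R)-6-methyl-3-methylene-6-(triethylsilyloxy)-7-(triisopropylsilyloxy)heptan-2-one | CC(=O)C(=C)CC[C@@](C)(O[Si](CC)(CC)CC)CO[Si](C(C)C)(C(C)C)C(C)C
F2 | step 8 | methyl 5-[(3R)-3-methyl-3-(triethylsilyloxy)-4-(triisopropylsilyloxy)butyl]-2,4-dioxocyclohexane-1-carboxylate | COC(=O)C1CC(CC[C@@](C)(O[Si](CC)(CC)CC)CO[Si](C(C)C)(C(C)C)C(C)C)C(=O)CC1=O
F3 | step 6 | (5R)-2-[(dimethylamino)methyl]-5-hydroxy-N-methoxy-N,5-dimethyl-6-(triisopropylsilyloxy)hexanamide | CON(C)C(=O)C(CN(C)C)CC[C@@](C)(O)CO[Si](C(C)C)(C(C)C)C(C)C
F0 | step 10 | none | none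
F4 | step 13 | (R)-6-acetyl-2-methyl-2-[(triisopropylsilyloxy)methyl]chroman-7-yl acetate | CC(=O)c1cc2CC[C@](C)(CO[Si](C(C)C)(C(C)C)C(C)C)Oc2cc1OC(C)=O
F5 | step 13 | (2R)-6-acetyl-4-bromo-2-methyl-2-[(triisopropylsilyloxy)methyl]chroman-7-yl acetate (C4 epimers) | CC(=O)c1cc2C(Br)C[C@](C)(CO[Si](C(C)C)(C(C)C)C(C)C)Oc2cc1OC(C)=O
F6 | step 13 | (R)-6-acetyl-2-methyl-2-[(triisopropylsilyloxy)methyl]-2H-chromen-7-yl acetate | CC(=O)c1cc2C=C[C@](C)(CO[Si](C(C)C)(C(C)C)C(C)C)Oc2cc1OC(C)=O
F7 | step 16 | 3-{[(2R)-6-acetyl-7-hydroxy-2-methyl-2H-chromen-2-yl]methoxy}-3-oxopropanoic acid | OC(=O)CC(=O)OC[C@@]1(C)C=Cc2cc(C(C)=O)c(O)cc2O1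
A1 | alternative 1 | 1-(5-bromo-2,4-dihydroxyphenyl)ethan-1-one | CC(=O)c1cc(Br)c(O)cc1O
A2 | alternative 1 | 2,2-dimethyl-1,3-dioxan-5-one | CC1(C)OCC(=O)CO1
A3 | alternative 1 | 6-bromo-7-hydroxy-2',2'-dimethylspiro[chromane-2,5'-[1,3]dioxan]-4-one | CC1(C)OCC2(CO1)CC(=O)c1cc(Br)c(O)cc1O2
A4 | alternative 1 | 6-bromo-7-hydroxy-2,2-bis(hydroxymethyl)chroman-4-one | OCC1(CO)CC(=O)c2cc(Br)c(O)cc2O1
A5 | alternative 2 | (R,Z)-1-{2,4-difluoro-5-[3-hydroxy-4-(4-methoxybenzyloxy)-3-methylbut-1-en-1-yl]phenyl}ethan-1-one | CC(=O)c1cc(/C=C\[C@@](C)(O)COCc2ccc(OC)cc2)c(F)cc1F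
A6 | alternative 2 | (R)-1-[7-fluoro-2-(4-methoxybenzyloxymethyl)-2-methyl-2H-chromen-6-yl]ethan-1-one | CC(=O)c1cc2C=C[C@](C)(COCc3ccc(OC)cc3)Oc2cc1F
A7 | alternative 3 | (R)-6-[2,2-bis(trimethylsilyloxy)vinyl]-2-(tert-butyldimethylsilyloxymethyl)-2-methyl-3,4-dihydro-2H-pyran | C[Si](C)(C)OC(O[Si](C)(C)C)=CC1=CCC[C@](C)(CO[Si](C)(C)C(C)(C)C)O1
A8 | alternative 3 | but-3-yn-2-one | CC(=O)C#C
A9 | alternative 3 | (R)-1-[2-(tert-butyldimethylsilyloxymethyl)-7-hydroxy-2-methylchroman-6-yl]ethan-1-one | CC(=O)c1cc2CC[C@](C)(CO[Si](C)(C)C(C)(C)C)Oc2cc1O
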